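## Retrosynthetic overview

1. Both oxiranes are made last: the tri-angelate triene 14 is epoxidised twice by Shi catalysts of opposite handedness, side chain first, ring second.
2. The ring trans-diol diester of 14 comes from rhodium-catalysed anti-SN2′ opening of the oxygen bridge of oxanorbornene 11 by angelic acid, then acylation of the two free hydroxyls.
3. The exocyclic methylene of 11 comes from methylenation of ketone 9.
4. Key step: Diels–Alder dearomatisation of 3-methylfuran by the (S)-α′-hydroxy enone 7. It joins all 15 skeletal carbons and forms the carbocycle (as a 7-oxanorbornene), with its three stereocentres relayed from the one carbinol centre.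
5. Enone 7 comes from methyl (S)-glycidate and two Grignard reagents. Ring order: carbocycle (oxabicycle) → bridge opened → side-chain oxirane → ring oxirane.

Assumption: the target is taken exactly as drawn, i.e. (1S,2S,3R,4R,6S) in 7-oxabicyclo[4.1.0]heptane numbering, (3S) in the butenyl chain, (2R) in the side-chain oxirane, all three esters angelates; all starting materials below are purchased.

## Route

Step 1
Reactants: 1 methyl (2S)-oxirane-2-carboxylate (methyl (S)-glycidate); 2 (2-methylprop-1-en-1-yl)magnesium bromide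
Product: 3 methyl (2S)-2-hydroxy-5-methylhex-4-enoate
Conditions: 2 (1.3 equiv, THF solution), CuI (10 mol %), THF, −78 → −40 °C; aq. NH4Cl
Reagents that add atoms: (2-methylprop-1-en-1-yl)magnesium bromide, CC(C)=C[Mg]Br
Why: Copper-catalysed SN2 opening of the epoxide at its unsubstituted carbon, faster than ester addition at this temperature; the C2 stereocentre is not touched and stays S.

Step 2
Reactants: 3 methyl (2S)-2-hydroxy-5-methylhex-4-enoate; 4 N,O-dimethylhydroxylamine hydrochloride; 5 vinylmagnesium bromide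
Product: 7 (4S)-4-hydroxy-7-methylocta-1,6-dien-3-one, via Weinreb amide 6 (not isolated)
Conditions: 4 (1.5 equiv), i-PrMgCl (4.5 equiv), THF, −20 °C, 1 h; then 5 (3 equiv), −20 → 0 °C; inverse quench into cold 1 M HCl; used at once
Reagents that add atoms: vinylmagnesium bromide, C=C[Mg]Br
Why: Weinreb ketone synthesis in one pot: the magnesium amide converts the ester into the N-methoxy-N-methyl amide, whose chelated adduct with the vinyl Grignard reagent stops at the ketone; the carbinol centre sits as its magnesium alkoxide and is not enolised, and the acidic inverse quench keeps the freed amine from adding to the enone.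

Step 3
Reactants: 7 (4S)-4-hydroxy-7-methylocta-1,6-dien-3-one; 8 3-methylfuran
Product: 9 (2S)-2-hydroxy-5-methyl-1-[(1S,2S,4S)-5-methyl-7-oxabicyclo[2.2.1]hept-5-en-2-yl]hex-4-en-1-one (acyl group endo, anti to the oxygen bridge)
Conditions: 8 (5 equiv), MgBr2·OEt2 (1.2 equiv), CH2Cl2, −78 → −40 °C, 24 h; cold aq. NaHCO3; chromatography at or below 20 °C
Reagents that add atoms: 3-methylfuran, Cc1ccoc1
Why: Lewis-acid-promoted Diels–Alder reaction: MgBr2 chelates the α′-hydroxy ketone into a planar five-membered ring with an s-cis enone, so the furan adds to the face opposite the CH2CH=CMe2 group (sets C2); furan C2, next to the methyl and carrying the largest HOMO coefficient, bonds to the enone CH2 ("para" orientation, as for isoprene and vinyl ketones under Lewis acid catalysis), and the kinetic endo mode sets C1 and C4 with the bridge anti to the acyl group.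

Step 4
Reactants: 9 (2S)-2-hydroxy-5-methyl-1-[(1S,2S,4S)-5-methyl-7-oxabicyclo[2.2.1]hept-5-en-2-yl]hex-4-en-1-one; 10 dibromomethane
Product: 11 (3S)-6-methyl-2-[(1S,2R,4S)-5-methyl-7-oxabicyclo[2.2.1]hept-5-en-2-yl]hepta-1,5-dien-3-ol
Conditions: Zn (9 equiv), 10 (3 equiv), TiCl4 (2.2 equiv), THF, aged at 5 °C; then 9, CH2Cl2, 0 °C → rt, 1 h; aq. NaHCO3
Reagents that add atoms: dibromomethane, BrCBr
Why: Takai–Lombardo methylenation with the non-basic zinc/titanium methylene reagent converts the ketone into the 1,1-disubstituted alkene without epimerising the enolisable ring carbon or eliminating the oxygen bridge, and it tolerates the free hydroxyl; no stereocentre is formed (the ring C2 descriptor changes from S to R only because the priorities change).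

Step 5
Reactants: 11 (3S)-6-methyl-2-[(1S,2R,4S)-5-methyl-7-oxabicyclo[2.2.1]hept-5-en-2-yl]hepta-1,5-dien-3-ol; 12 angelic acid, (2Z)-2-methylbut-2-enoic acid
Product: 13 (1R,5R,6R)-6-hydroxy-5-[(3S)-3-hydroxy-6-methylhepta-1,5-dien-2-yl]-2-methylcyclohex-2-en-1-yl (2Z)-2-methylbut-2-enoate
Conditions: [Rh(cod)Cl]2 (5 mol %; cod = cycloocta-1,5-diene), Fe(C5H4PPh2)2 (dppf, 11 mol %), 12 (5 equiv), Et3N (2.5 equiv), THF, 60 °C, 12 h
Reagents that add atoms: angelic acid, C/C=C(/C)C(=O)O
Why: Proposed new method: the rhodium–diphosphine catalyst binds the exo face of the strained alkene and inserts with retention into the bridgehead C4–O bond (the other insertion would force attack on the methyl-bearing carbon and place the metal beside the endo side chain); angelate then attacks the allyl-rhodium species at the unsubstituted alkene carbon C6 from the endo face, anti to the metal, so the new ester oxygen is trans to the retained C1 hydroxyl and the alkene moves to the methyl-bearing C4=C5 position; the closest known reaction type is the Lautens rhodium-catalysed anti-SN2′ ring opening of oxabicyclic alkenes with carboxylate nucleophiles.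

Step 6
Reactants: 13 (1R,5R,6R)-6-hydroxy-5-[(3S)-3-hydroxy-6-methylhepta-1,5-dien-2-yl]-2-methylcyclohex-2-en-1-yl (2Z)-2-methylbut-2-enoate; 12 angelic acid
Product: 14 (1R,2R,6R)-3-methyl-6-{(3S)-6-methyl-3-{[(2Z)-2-methylbut-2-enoyl]oxy}hepta-1,5-dien-2-yl}cyclohex-3-ene-1,2-diyl bis[(2Z)-2-methylbut-2-enoate]
Conditions: 12 (4 equiv), 2,4,6-Cl3C6H2COCl (4 equiv), Et3N (8 equiv), toluene, rt, 2 h; then 13, 70 °C, 6 h
Reagents that add atoms: angelic acid, C/C=C(/C)C(=O)O
Why: Yamaguchi-type esterification through the angelic 2,4,6-trichlorobenzoic mixed anhydride, used without a nucleophilic catalyst, is the established way to acylate hindered secondary alcohols with angelate without Z→E isomerisation to tiglate; both hydroxyls are esterified, no stereocentre is touched, and any earlier 1,2-acyl shift between the ring oxygens is harmless because both end as angelates.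

Step 7
Reactants: 14 (1R,2R,6R)-3-methyl-6-{(3S)-6-methyl-3-{[(2Z)-2-methylbut-2-enoyl]oxy}hepta-1,5-dien-2-yl}cyclohex-3-ene-1,2-diyl bis[(2Z)-2-methylbut-2-enoate]
Product: 15 (1R,2R,6R)-6-{(3S)-4-[(2R)-3,3-dimethyloxiran-2-yl]-3-{[(2Z)-2-methylbut-2-enoyl]oxy}but-1-en-2-yl}-3-methylcyclohex-3-ene-1,2-diyl bis[(2Z)-2-methylbut-2-enoate]
Conditions: 1,2:4,5-di-O-isopropylidene-β-D-erythro-2,3-hexodiulo-2,6-pyranose (D-fructose-derived Shi ketone, 30 mol %), KHSO5 (1.4 equiv, as 2KHSO5·KHSO4·K2SO4), K2CO3 (5.8 equiv), Bu4NHSO4 (5 mol %), MeCN/CH2(OMe)2/aq. Na2B4O7 buffer (pH 10.5), 0 °C, stopped when 14 is consumed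
Reagents that add atoms: potassium peroxymonosulfate, [K+].[O-]S(=O)(=O)OO
Why: Shi asymmetric epoxidation: the chiral dioxirane reacts first with the unhindered, most electron-rich prenyl alkene (the ring and exocyclic alkenes are deactivated by allylic esters, the ring alkene is also mismatched with this catalyst enantiomer, the angelates are electron-poor), and the spiro transition state sets the oxirane CH carbon as R under reagent control.

Step 8
Reactants: 15 (1R,2R,6R)-6-{(3S)-4-[(2R)-3,3-dimethyloxiran-2-yl]-3-{[(2Z)-2-methylbut-2-enoyl]oxy}but-1-en-2-yl}-3-methylcyclohex-3-ene-1,2-diyl bis[(2Z)-2-methylbut-2-enoate]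
Product: 16 (1S,2S,3R,4R,6S)-4-{(3S)-4-[(2R)-3,3-dimethyloxiran-2-yl]-3-{[(2Z)-2-methylbut-2-enoyl]oxy}but-1-en-2-yl}-1-methyl-7-oxabicyclo[4.1.0]heptane-2,3-diyl bis[(2Z)-2-methylbut-2-enoate] (CNP0258231.1)
Conditions: enantiomer of the Shi ketone (L-fructose series, 2 × 30 mol %), KHSO5 (2 × 1.2 equiv, as 2KHSO5·KHSO4·K2SO4), K2CO3, Bu4NHSO4 (5 mol %), MeCN/CH2(OMe)2/aq. Na2B4O7 buffer (pH 10.5), 0 °C, 6 h
Reagents that add atoms: potassium peroxymonosulfate, [K+].[O-]S(=O)(=O)OO
Why: Shi asymmetric epoxidation with the enantiomeric ketone: for this 1-methylcyclohexene-type alkene the spiro transition state delivers oxygen to the face anti to the allylic C2 angelate and syn to the C1 angelate, so catalyst and substrate preferences reinforce each other and both oxirane carbons are set as in the target, while the 1,1-disubstituted and angelate alkenes react much more slowly.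

## Compound list

1 | methyl (2S)-oxirane-2-carboxylate | COC(=O)[C@@H]1CO1 | starting material
2 | (2-methylprop-1-en-1-yl)magnesium bromide | CC(C)=C[Mg]Br | starting material
3 | methyl (2S)-2-hydroxy-5-methylhex-4-enoate | COC(=O)[C@@H](O)CC=C(C)C | intermediate
4 | N,O-dimethylhydroxylamine hydrochloride | CNOC.Cl | starting material
5 | vinylmagnesium bromide | C=C[Mg]Br | starting material
6 | (2S)-2-hydroxy-N-methoxy-N,5-dimethylhex-4-enamide | CON(C)C(=O)[C@@H](O)CC=C(C)C | intermediate (not isolated)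
7 | (4S)-4-hydroxy-7-methylocta-1,6-dien-3-one | C=CC(=O)[C@@H](O)CC=C(C)C | intermediate
8 | 3-methylfuran | Cc1ccoc1 | starting material
9 | (2S)-2-hydroxy-5-methyl-1-[(1S,2S,4S)-5-methyl-7-oxabicyclo[2.2.1]hept-5-en-2-yl]hex-4-en-1-one | CC(C)=CC[C@H](O)C(=O)[C@H]1C[C@@H]2O[C@H]1C=C2C | intermediate
10 | dibromomethane | BrCBr | starting material
11 | (3S)-6-methyl-2-[(1S,2R,4S)-5-methyl-7-oxabicyclo[2.2.1]hept-5-en-2-yl]hepta-1,5-dien-3-ol | CC(C)=CC[C@H](O)C(=C)[C@H]1C[C@@H]2O[C@H]1C=C2C | intermediate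
12 | angelic acid, (2Z)-2-methylbut-2-enoic acid | C/C=C(/C)C(=O)O | starting material
13 | (1R,5R,6R)-6-hydroxy-5-[(3S)-3-hydroxy-6-methylhepta-1,5-dien-2-yl]-2-methylcyclohex-2-en-1-yl (2Z)-2-methylbut-2-enoate | C=C([C@H](CC=C(C)C)O)[C@H]1CC=C(C)[C@@H](OC(=O)/C(C)=C\C)[C@@H]1O | intermediate
14 | (1R,2R,6R)-3-methyl-6-{(3S)-6-methyl-3-{[(2Z)-2-methylbut-2-enoyl]oxy}hepta-1,5-dien-2-yl}cyclohex-3-ene-1,2-diyl bis[(2Z)-2-methylbut-2-enoate] | C=C([C@H](CC=C(C)C)OC(=O)/C(C)=C\C)[C@H]1CC=C(C)[C@@H](OC(=O)/C(C)=C\C)[C@@H]1OC(=O)/C(C)=C\C | intermediate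
15 | (1R,2R,6R)-6-{(3S)-4-[(2R)-3,3-dimethyloxiran-2-yl]-3-{[(2Z)-2-methylbut-2-enoyl]oxy}but-1-en-2-yl}-3-methylcyclohex-3-ene-1,2-diyl bis[(2Z)-2-methylbut-2-enoate] | C=C([C@H](C[C@H]1OC1(C)C)OC(=O)/C(C)=C\C)[C@H]1CC=C(C)[C@@H](OC(=O)/C(C)=C\C)[C@@H]1OC(=O)/C(C)=C\C | intermediate
16 | (1S,2S,3R,4R,6S)-4-{(3S)-4-[(2R)-3,3-dimethyloxiran-2-yl]-3-{[(2Z)-2-methylbut-2-enoyl]oxy}but-1-en-2-yl}-1-methyl-7-oxabicyclo[4.1.0]heptane-2,3-diyl bis[(2Z)-2-methylbut-2-enoate] | C=C([C@H](C[C@H]1OC1(C)C)OC(=O)/C(C)=C\C)[C@H]1C[C@@H]2O[C@]2(C)[C@@H](OC(=O)/C(C)=C\C)[C@@H]1OC(=O)/C(C)=C\C | target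

## Step count and risks

Total step count: 8. Longest linear sequence: 8 steps (1 → 16); all other inputs are purchased.

The three steps most likely to fail:

**Step 3 (Diels–Alder).** Regiochemistry, endo/exo ratio and π-face selectivity must all go the right way at once, and the faces are told apart only by H versus CH2CH=CMe2 on the chelate. The adduct can also revert, and the furan can instead undergo Friedel–Crafts conjugate alkylation.
Fallback, setting out from 8 and coming back at 9: the absolute configuration is taken from a catalyst and the side chain is added afterwards. 3-Methylfuran 8 reacts with purchased 3-acryloyl-1,3-oxazolidin-2-one under [Cu(t-Bu-box)](SbF6)2 (10 mol %, CH2Cl2, −78 °C), where t-Bu-box is 2,2′-(propane-2,2-diyl)bis(4-tert-butyl-4,5-dihydro-1,3-oxazole) in the enantiomer that gives the 1S,2S,4S adduct; this catalyst class is proven for furan itself. The product is the endo imide 3-{[(1S,2S,4S)-5-methyl-7-oxabicyclo[2.2.1]hept-5-en-2-yl]carbonyl}-1,3-oxazolidin-2-one F1. AlMe3 with MeNH(OMe)·HCl turns it into the Weinreb amide (1S,2S,4S)-N-methoxy-N,5-dimethyl-7-oxabicyclo[2.2.1]hept-5-ene-2-carboxamide F2. (4-Methylpent-3-en-1-yl)magnesium bromide then gives the ketone 5-methyl-1-[(1S,2S,4S)-5-methyl-7-oxabicyclo[2.2.1]hept-5-en-2-yl]hex-4-en-1-one F3. Kinetic enolisation on the CH2 side (KN(SiMe3)2, THF, −78 °C) and Davis hydroxylation with the enantiomer of (camphorsulfonyl)oxaziridine that gives the 2S alcohol lead to 9.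

**Step 5 (rhodium-catalysed ring opening).** There is no direct precedent for a carboxylic acid nucleophile on a methyl-substituted oxanorbornene that is not benzo-fused. Insertion into the other C–O bond, interference by the free allylic alcohol and angelate-to-tiglate isomerisation are all possible.
Fallback, setting out from 11 and coming back at 14: the acyloxylation is replaced by alcoholysis with a removable benzylic alcohol, a nucleophile class better documented for such oxabicycles, and the ring angelates are introduced by acylation instead. Compound 11 with 4-methoxybenzyl alcohol (5 equiv), [Rh(cod)2]OTf and Fe(C5H4PPh2)2 in THF at 65 °C gives (1R,2R,6R)-6-[(3S)-3-hydroxy-6-methylhepta-1,5-dien-2-yl]-2-[(4-methoxyphenyl)methoxy]-3-methylcyclohex-3-en-1-ol F4. DDQ in wet CH2Cl2 with pH 7 buffer removes the benzyl group to give the triol (1R,2R,6R)-6-[(3S)-3-hydroxy-6-methylhepta-1,5-dien-2-yl]-3-methylcyclohex-3-ene-1,2-diol F5. Three-fold acylation under the conditions of step 6 then gives 14.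

**Step 8 (ring epoxidation).** The ring alkene is hindered and deactivated by its allylic ester, so the Shi dioxirane may react slowly. The face selectivity rests on a model for simple 1-methylcyclohexenes, and prolonged reaction may touch the exocyclic alkene.
Fallback, setting out from 11 and coming back at 16: the ring oxirane is made by hydroxyl direction before the last ring hydroxyl is acylated. Compound 11 is first angeloylated at its only hydroxyl (conditions of step 6) to give (3S)-6-methyl-2-[(1S,2R,4S)-5-methyl-7-oxabicyclo[2.2.1]hept-5-en-2-yl]hepta-1,5-dien-3-yl (2Z)-2-methylbut-2-enoate F6. The ring opening of step 5 then gives (1R,5R,6R)-6-hydroxy-2-methyl-5-{(3S)-6-methyl-3-{[(2Z)-2-methylbut-2-enoyl]oxy}hepta-1,5-dien-2-yl}cyclohex-2-en-1-yl (2Z)-2-methylbut-2-enoate F7. Its single free hydroxyl is homoallylic to the ring alkene and sits on the face that must carry the oxirane, so VO(acac)2 with t-BuOOH (CH2Cl2, 0 °C → rt) gives the cis-epoxy alcohol (1S,2S,3R,4R,6S)-3-hydroxy-1-methyl-4-{(3S)-6-methyl-3-{[(2Z)-2-methylbut-2-enoyl]oxy}hepta-1,5-dien-2-yl}-7-oxabicyclo[4.1.0]heptan-2-yl (2Z)-2-methylbut-2-enoate F8. Acylation as in step 6 gives (1S,2S,3R,4R,6S)-1-methyl-4-{(3S)-6-methyl-3-{[(2Z)-2-methylbut-2-enoyl]oxy}hepta-1,5-dien-2-yl}-7-oxabicyclo[4.1.0]heptane-2,3-diyl bis[(2Z)-2-methylbut-2-enoate] F9. The D-series Shi epoxidation of step 7 on the remaining prenyl alkene then gives 16.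

## Further compounds

F1 | step 3 | 3-{[(1S,2S,4S)-5-methyl-7-oxabicyclo[2.2.1]hept-5-en-2-yl]carbonyl}-1,3-oxazolidin-2-one | O=C([C@H]1C[C@@H]2O[C@H]1C=C2C)N1CCOC1=O
F2 | step 3 | (1S,2S,4S)-N-methoxy-N,5-dimethyl-7-oxabicyclo[2.2.1]hept-5-ene-2-carboxamide | CON(C)C(=O)[C@H]1C[C@@H]2O[C@H]1C=C2C
F3 | step 3 | 5-methyl-1-[(1S,2S,4S)-5-methyl-7-oxabicyclo[2.2.1]hept-5-en-2-yl]hex-4-en-1-one | CC(C)=CCCC(=O)[C@H]1C[C@@H]2O[C@H]1C=C2C
F4 | step 5 | (1R,2R,6R)-6-[(3S)-3-hydroxy-6-methylhepta-1,5-dien-2-yl]-2-[(4-methoxyphenyl)methoxy]-3-methylcyclohex-3-en-1-ol | C=C([C@H](CC=C(C)C)O)[C@H]1CC=C(C)[C@@H](OCc2ccc(OC)cc2)[C@@H]1O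
F5 | step 5 | (1R,2R,6R)-6-[(3S)-3-hydroxy-6-methylhepta-1,5-dien-2-yl]-3-methylcyclohex-3-ene-1,2-diol | C=C([C@H](CC=C(C)C)O)[C@H]1CC=C(C)[C@@H](O)[C@@H]1O
F6 | step 8 | (3S)-6-methyl-2-[(1S,2R,4S)-5-methyl-7-oxabicyclo[2.2.1]hept-5-en-2-yl]hepta-1,5-dien-3-yl (2Z)-2-methylbut-2-enoate | CC(C)=CC[C@H](OC(=O)/C(C)=C\C)C(=C)[C@H]1C[C@@H]2O[C@H]1C=C2C
F7 | step 8 | (1R,5R,6R)-6-hydroxy-2-methyl-5-{(3S)-6-methyl-3-{[(2Z)-2-methylbut-2-enoyl]oxy}hepta-1,5-dien-2-yl}cyclohex-2-en-1-yl (2Z)-2-methylbut-2-enoate | C=C([C@H](CC=C(C)C)OC(=O)/C(C)=C\C)[C@H]1CC=C(C)[C@@H](OC(=O)/C(C)=C\C)[C@@H]1O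
F8 | step 8 | (1S,2S,3R,4R,6S)-3-hydroxy-1-methyl-4-{(3S)-6-methyl-3-{[(2Z)-2-methylbut-2-enoyl]oxy}hepta-1,5-dien-2-yl}-7-oxabicyclo[4.1.0]heptan-2-yl (2Z)-2-methylbut-2-enoate | C=C([C@H](CC=C(C)C)OC(=O)/C(C)=C\C)[C@H]1C[C@@H]2O[C@]2(C)[C@@H](OC(=O)/C(C)=C\C)[C@@H]1O
F9 | step 8 | (1S,2S,3R,4R,6S)-1-methyl-4-{(3S)-6-methyl-3-{[(2Z)-2-methylbut-2-enoyl]oxy}hepta-1,5-dien-2-yl}-7-oxabicyclo[4.1.0]heptane-2,3-diyl bis[(2Z)-2-methylbut-2-enoate] | C=C([C@H](CC=C(C)C)OC(=O)/C(C)=C\C)[C@H]1C[C@@H]2O[C@]2(C)[C@@H](OC(=O)/C(C)=C\C)[C@@H]1OC(=O)/C(C)=C\C
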